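Locants used throughout: ring atoms O1, C2 (methyl), C3, C4, C5, C6 as in the target; C7 is the formyl carbon on C3; Cα is the CH2 of the acetate arm on C4. The same locants are used for the corresponding atoms of every intermediate.

## Analysis of the target

The target 19 is a 3,4-dihydro-2H-pyran whose C5=C6 double bond is an enol ether conjugated with the C5 methyl ester, that is, a vinylogous carbonate. The saturated half carries three contiguous stereocentres: C2 (S, methyl), C3 (R, formyl) and C4 (R, acetate arm ending in the 2-(3,4-dihydroxyphenyl)ethyl ester). The formyl group is trans to both neighbours and the methyl group is cis to the arm, so all three substituents can sit pseudo-equatorially on the half-chair; the wanted isomer should also be the stable one. The C3 aldehyde is β to O1: enolisation at C3 allows epimerisation and expulsion of O1 as the enol of a formyl ester, which opens the ring. The free catechol does not tolerate oxidants or strong base, and the two different esters must not be exchanged. The difficulty is to set three adjacent centres bearing three different carbon substituents, to bring C6 and C7 to the aldehyde oxidation level next to two esters, and to uncover the aldehyde and the catechol only at the end. The route rests on one feature: C5 lies between its ester carbon and C6, and C6 is bonded to O1, so with C6 at the carboxyl level the unit O1–C6–C5(CO2Me) is a methyl malonate ester of the C2 hydroxyl, while C4 is the β-carbon of the arm ester and can accept that malonate carbanion.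

## Retrosynthetic reasoning

19 to 18. The two aryl C–O bonds of the catechol are masked as a cyclic ketal. The catechol is uncovered last because the steps before it use an oxidant and a hypervalent iodine reagent that a free catechol would not survive.

18 to 16 (through 17). The C7 aldehyde is traced back to a primary 4-methoxybenzyl ether. Keeping C7 at the alcohol level until the ring and the C5=C6 bond are complete means the β-alkoxy aldehyde never meets base. The forward steps must remove the benzyl-type ether without touching the electron-rich benzodioxole and oxidise the alcohol under neutral conditions.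

16 to 15 to 14. The C6–H bond is traced back to the carbonyl group of a δ-lactone whose C5 also carries the methyl ester. The lactone carbonyl is activated as its enol triflate and the triflate is replaced by hydride under palladium catalysis, which also makes C5 trigonal. Nothing is cut in the skeleton; the gain is that C6 may be a carboxyl carbon in the ring-forming step.

14 to 13. The C4–C5 bond is cut. This is the only ring bond whose two ends are naturally polarised once C6 is a carbonyl: C5 is a malonate carbon and C4 is the β-carbon of an E-enoate. The cut removes the ring and the C4 and C5 stereocentres and leaves an open chain with only C2 and C3. The forward reaction must close the six-membered ring and place the arm trans to the C3 substituent.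

13 to 11 and 12. The O1–C6 ester bond is cut, giving the secondary alcohol 11 and the acid chloride 12. Alcohol 11 comes from its silyl ether 10, because the hydroxyl has to be masked while the neighbouring ester is reduced.

10 to 5 and 9. The C4=Cα double bond is cut by an olefination between aldehyde 5 and phosphonate 9. This brings in the complete arm, including the protected aryl ethyl ester, in one convergent step, so the two esters of the target never need to be told apart later. Phosphonate 9 comes from alcohol 7 and acid 8, and 7 from hydroxytyrosol 6.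

5 to 4 to 3 to 1 and 2. The C3–C7 bond is cut. The enolate carbon of the chiral-pool hydroxy ester 1 is alkylated by the chloromethyl ether 2; C2 is bought and C3 is set from it with anti selectivity. The ester carbon of 1 becomes C4 after partial reduction.

## Alternatives that were turned down

Alternative 1: Both C4–C5 and C3–C7 are cut, so that C5, C6, C7 and the methyl ester come from the enol A3 of methyl diformylacetate, and C2, C3, C4 and the arm come from the β,γ-unsaturated lactone A2. In the forward direction irradiation joins A3 to the ring alkene of A2 in a De Mayo [2+2] cycloaddition, and the cyclobutanol opens by retro-aldol to the lactone A1. In its favour, two C–C bonds form in one step, and a single facial choice (anti to the C2 methyl) fixes both C3 and C4 because the addition is cis. C6 and C7 also arrive at the aldehyde level, so no triflate chemistry and no late oxidation are needed; on step count and oxidation-state economy this plan is stronger than the chosen one. Against it, the alkene of A2 is unconjugated and barely polarised, so the orientation of the cycloaddition is not secured, and the reverse orientation exchanges the positions of C5 and C7. A2 also tends to slip into conjugation. A1 must then undergo a ring switch: the lactone has to be opened by alcohol 7 and O1 has to close on C6, while the hydroxymethylene group prefers to form a lactol with C7, which is the wrong heterocycle. The chosen route gives up the brevity; in return the tether allows C5 to reach only C4, and O1 is bonded to the future C6 before the ring forms.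

Alternative 2: The O1–C6 bond is cut and C2 is traced back to a ketone. In the forward direction a ketoreductase reduces the racemic keto triester A5 at C2 while C3 epimerises, and the new hydroxyl lactonises onto one of the two diastereotopic arms to give A4. In its favour, the absolute configuration comes from a catalyst, the precursor is racemic and cheap, and C2 and C3 are set together; on catalysis and scalability it is stronger than the chosen route, which draws on the chiral pool. Against it, A4 lacks the C5 ester, so C5 must later be acylated, which leads to a malonate-type lactone like 14 and to the same C6 problem. The C3 tert-butyl ester must be brought to the aldehyde level without epimerisation. The arm methyl ester must be exchanged for the aryl ethyl ester in the presence of a more electrophilic lactone. An enzyme accepting this branched substrate must also be found by screening. The chosen route carries the right arm ester from the olefination onwards, has the C5 ester in place at ring closure and needs one oxidation at C7.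

Alternative 3: The C3–C4 bond is cut. In the forward direction the aldehyde A7 forms an enamine with a secondary-amine catalyst of the diarylprolinol silyl ether class, and C3 attacks C4 of the tethered dienoate (6-exo-trig) to give A6, which is identical with 18. In its favour, the product is one deprotection from the target, C6 and C7 need no redox change, and the new centres are under catalyst control; this is clearly the shortest plan and is stronger than the chosen route on step count. Against it, the enamine is generated at C3 while C2 carries O1 as a vinylogous carboxylate leaving group, so β-elimination competes before any ring protects the system. The acceptor is a push–pull dienoate that the O1 donor makes less electrophilic. The catalyst must also match the existing C2 centre, and C3 of the product stays epimerisable under the amine. The chosen route spends about five more steps; in return C3 never becomes nucleophilic while O1 can leave, and the β-alkoxy aldehyde appears only under neutral conditions.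

Key step: step 9

Remark on the chemistry: 4-methoxybenzyl chloromethyl ether (2) is taken as a purchasable reagent and is used fresh, since it hydrolyses readily.
Remark on the chemistry: lactone 14 is written as the C5 epimer with the ester equatorial; this centre is enolisable and is removed in step 10, so its configuration has no bearing on the route.

## Route

Step 1
Reactants: 1 methyl (S)-3-hydroxybutanoate; 2 4-methoxybenzyl chloromethyl ether
Product: 3 methyl (2S,3S)-3-hydroxy-2-{[(4-methoxyphenyl)methoxy]methyl}butanoate
Conditions: LiN(iPr)2 (2.2 equiv), THF, −78 → −20 °C; then 2 (1.1 equiv), DMPU, −78 → −20 °C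
Reagents that add atoms: none
Why: Fráter–Seebach alkylation: the chelated lithium alkoxide–enolate dianion of 1 is alkylated at carbon on the face away from the methyl group of the six-membered chelate, which should give the anti (2S,3S) product and so sets C3 from C2. The α-chloro ether is reactive enough at low temperature, and using about one equivalent should keep O-alkylation of the alkoxide down.

Step 2
Reactants: 3 methyl (2S,3S)-3-hydroxy-2-{[(4-methoxyphenyl)methoxy]methyl}butanoate
Product: 4 methyl (2S,3S)-2-{[(4-methoxyphenyl)methoxy]methyl}-3-[(triethylsilyl)oxy]butanoate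
Conditions: Et3SiCl, imidazole, DMF, 0 °C → rt
Reagents that add atoms: chlorotriethylsilane, CC[Si](Cl)(CC)CC
Why: Standard silylation of a secondary alcohol; the triethylsilyl ether survives hydride and olefination conditions and later leaves under mild acid that spares the 4-methoxybenzyl ether and the benzodioxole.

Step 3
Reactants: 4 methyl (2S,3S)-2-{[(4-methoxyphenyl)methoxy]methyl}-3-[(triethylsilyl)oxy]butanoate
Product: 5 (2S,3S)-2-{[(4-methoxyphenyl)methoxy]methyl}-3-[(triethylsilyl)oxy]butanal
Conditions: iBu2AlH (1.1 equiv), CH2Cl2, −78 °C; MeOH, aq. potassium sodium tartrate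
Reagents that add atoms: none
Why: Partial reduction of an ester with iBu2AlH: the tetrahedral aluminium hemiacetal persists at −78 °C and collapses to the aldehyde only on quench. The conditions are not basic, so the α-centre should be kept; the aldehyde is used directly.

Step 4
Reactants: 6 hydroxytyrosol
Product: 7 2-(2,2-dimethyl-1,3-benzodioxol-5-yl)ethan-1-ol
Conditions: Me2C(OMe)2, TsOH·H2O (cat.), toluene, reflux (4 Å MS); then AcOH/H2O/THF, rt
Reagents that add atoms: 2,2-dimethoxypropane, COC(C)(C)OC
Why: Acid-catalysed ketal exchange closes the five-membered benzodioxole on the catechol and is driven by removal of methanol; any mixed ketal on the primary hydroxyl is hydrolysed in the mild aqueous acid work-up.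

Step 5
Reactants: 7 2-(2,2-dimethyl-1,3-benzodioxol-5-yl)ethan-1-ol; 8 (diethoxyphosphoryl)acetic acid
Product: 9 2-(2,2-dimethyl-1,3-benzodioxol-5-yl)ethyl (diethoxyphosphoryl)acetate
Conditions: DCC, DMAP (cat.), CH2Cl2, 0 °C → rt
Reagents that add atoms: none
Why: Steglich esterification of a primary alcohol with a carbodiimide-activated acid; no other nucleophilic group is present.

Step 6
Reactants: 5 (2S,3S)-2-{[(4-methoxyphenyl)methoxy]methyl}-3-[(triethylsilyl)oxy]butanal; 9 2-(2,2-dimethyl-1,3-benzodioxol-5-yl)ethyl (diethoxyphosphoryl)acetate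
Product: 10 2-(2,2-dimethyl-1,3-benzodioxol-5-yl)ethyl (2E,4S,5S)-4-{[(4-methoxyphenyl)methoxy]methyl}-5-[(triethylsilyl)oxy]hex-2-enoate
Conditions: LiCl, iPr2NEt, MeCN, 0 °C → rt
Reagents that add atoms: none
Why: Horner–Wadsworth–Emmons olefination under Masamune–Roush conditions: the lithium-chelated phosphonate is deprotonated by a tertiary amine, mild enough that the α-branched, β-oxygenated aldehyde should neither epimerise nor eliminate. The stabilised phosphonate should give the E-enoate.

Step 7
Reactants: 10 2-(2,2-dimethyl-1,3-benzodioxol-5-yl)ethyl (2E,4S,5S)-4-{[(4-methoxyphenyl)methoxy]methyl}-5-[(triethylsilyl)oxy]hex-2-enoate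
Product: 11 2-(2,2-dimethyl-1,3-benzodioxol-5-yl)ethyl (2E,4S,5S)-5-hydroxy-4-{[(4-methoxyphenyl)methoxy]methyl}hex-2-enoate
Conditions: AcOH/THF/H2O (3:1:1), rt
Reagents that add atoms: none
Why: Acid-catalysed hydrolysis of a triethylsilyl ether; the 4-methoxybenzyl ether and the benzodioxole need much stronger acid. The E-geometry keeps the freed hydroxyl from lactonising onto the enoate.

Step 8
Reactants: 11 2-(2,2-dimethyl-1,3-benzodioxol-5-yl)ethyl (2E,4S,5S)-5-hydroxy-4-{[(4-methoxyphenyl)methoxy]methyl}hex-2-enoate; 12 methyl malonyl chloride (methyl 3-chloro-3-oxopropanoate)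
Product: 13 1-[(2S,3S,4E)-6-[2-(2,2-dimethyl-1,3-benzodioxol-5-yl)ethoxy]-3-{[(4-methoxyphenyl)methoxy]methyl}-6-oxohex-4-en-2-yl] 3-methyl propanedioate
Conditions: pyridine, CH2Cl2, 0 °C
Reagents that add atoms: none
Why: Acylation of a secondary alcohol by an acid chloride; pyridine is too weak a base to generate the malonate carbanion, so the Michael donor is installed without premature closure.

Step 9
Reactants: 13 1-[(2S,3S,4E)-6-[2-(2,2-dimethyl-1,3-benzodioxol-5-yl)ethoxy]-3-{[(4-methoxyphenyl)methoxy]methyl}-6-oxohex-4-en-2-yl] 3-methyl propanedioate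
Product: 14 methyl (3R,4R,5S,6S)-4-{2-[2-(2,2-dimethyl-1,3-benzodioxol-5-yl)ethoxy]-2-oxoethyl}-5-{[(4-methoxyphenyl)methoxy]methyl}-6-methyl-2-oxooxane-3-carboxylate
Conditions: Cs2CO3 (0.3 equiv), MeCN, 0 °C → rt; AcOH quench
Reagents that add atoms: none
Why: Cs2CO3 deprotonates only the malonate CH2, by far the most acidic site, and the carbanion C5, held to C2 through O1–C6(=O), adds to C4 of the E-enoate; the arm ester enolate so formed is protonated by the next malonate, so the base turns over. The closest known reaction type is the base-mediated intramolecular Michael addition of tethered malonates to enoates that gives substituted δ-lactones. The ring O1–C2–C3–C4–C5–C6 closes 6-exo-trig, with the C4=Cα bond outside the ring. C4 is controlled by C3: in the chair-like transition state the C2 methyl and the C3 4-methoxybenzyloxymethyl group are equatorial and C3–H lies near the plane of the enoate (least allylic strain), so C5 arrives on the face of C4 that lies on the C2 side and the arm ends up equatorial, trans to the C3 substituent and cis to the C2 methyl. C5 settles by enolisation of the malonate-type lactone with its ester equatorial; it is erased in step 10. The step needs chemoselective deprotonation, exo closure and facial selectivity at C4; the tether length rules out other ring sizes, and the weakly acidic γ-hydrogen at C3 rules out elimination of the malonate under carbonate. Retro-Michael cleavage needs the sparsely populated arm enolate, so the selectivity is taken as kinetic, and equilibration towards the all-equatorial lactone on warming is only a corrective option.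

Step 10
Reactants: 14 methyl (3R,4R,5S,6S)-4-{2-[2-(2,2-dimethyl-1,3-benzodioxol-5-yl)ethoxy]-2-oxoethyl}-5-{[(4-methoxyphenyl)methoxy]methyl}-6-methyl-2-oxooxane-3-carboxylate
Product: 15 methyl (2S,3S,4R)-4-{2-[2-(2,2-dimethyl-1,3-benzodioxol-5-yl)ethoxy]-2-oxoethyl}-3-{[(4-methoxyphenyl)methoxy]methyl}-2-methyl-6-[(trifluoromethanesulfonyl)oxy]-3,4-dihydro-2H-pyran-5-carboxylate
Conditions: NaH (1.05 equiv), THF, 0 °C; then N-(5-chloropyridin-2-yl)bis(trifluoromethanesulfonimide), −78 → 0 °C; rapid filtration through silica
Reagents that add atoms: N-(5-chloropyridin-2-yl)-1,1,1-trifluoro-N-(trifluoromethanesulfonyl)methanesulfonamide, O=S(=O)(N(c1ccc(Cl)cn1)S(=O)(=O)C(F)(F)F)C(F)(F)F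
Why: Proposed new method: the sodium enolate of 14 is a malonate-type enolate with two oxygen termini; sulfonylation at the lactone oxygen gives the endocyclic push–pull alkene C5=C6 with the methyl ester still conjugated, whereas sulfonylation at the ester oxygen would give a fully substituted exocyclic ketene acetal with allylic strain against the C4 arm, and the lactone carbonyl, the better acceptor, should carry more of the enolate charge; the closest known reaction types are the enol triflation of cyclic β-keto esters with triflimide reagents and the formation of ketene acetal triflates from lactone enolates. C5 becomes trigonal, so its configuration is lost.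

Step 11
Reactants: 15 methyl (2S,3S,4R)-4-{2-[2-(2,2-dimethyl-1,3-benzodioxol-5-yl)ethoxy]-2-oxoethyl}-3-{[(4-methoxyphenyl)methoxy]methyl}-2-methyl-6-[(trifluoromethanesulfonyl)oxy]-3,4-dihydro-2H-pyran-5-carboxylate
Product: 16 methyl (2S,3S,4R)-4-{2-[2-(2,2-dimethyl-1,3-benzodioxol-5-yl)ethoxy]-2-oxoethyl}-3-{[(4-methoxyphenyl)methoxy]methyl}-2-methyl-3,4-dihydro-2H-pyran-5-carboxylate
Conditions: Pd(PPh3)4 (5 mol %), HCO2H, Et3N, DMF, 50 °C
Reagents that add atoms: none
Why: Palladium-catalysed formate reduction of a vinyl triflate: zerovalent palladium inserts into the electron-poor C6–OTf bond, formate exchanges for triflate and loses CO2 to give a palladium hydride, and reductive elimination forms C6–H. The benzyl-type ether, the benzodioxole and both esters are inert to this homogeneous system, and C4 is not touched.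

Step 12
Reactants: 16 methyl (2S,3S,4R)-4-{2-[2-(2,2-dimethyl-1,3-benzodioxol-5-yl)ethoxy]-2-oxoethyl}-3-{[(4-methoxyphenyl)methoxy]methyl}-2-methyl-3,4-dihydro-2H-pyran-5-carboxylate
Product: 18 methyl (2S,3R,4R)-4-{2-[2-(2,2-dimethyl-1,3-benzodioxol-5-yl)ethoxy]-2-oxoethyl}-3-formyl-2-methyl-3,4-dihydro-2H-pyran-5-carboxylate, via primary alcohol 17 (not isolated)
Conditions: DDQ, CH2Cl2/pH 7 buffer, 0 °C; extractive work-up; then Dess–Martin periodinane, NaHCO3, CH2Cl2, 0 °C → rt
Reagents that add atoms: none
Why: DDQ abstracts hydride from the 4-methoxybenzyl ether to give an oxocarbenium ion that water cleaves; the benzodioxole has no oxygen-bearing benzylic position and the enol ether is electron-poor, so both should be spared. Alcohol 17 could lactonise onto the arm ester, so it is oxidised at once with buffered Dess–Martin periodinane, which is neutral enough to leave the β-alkoxy aldehyde and its C3 centre, already in the stable trans,trans arrangement, intact.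

Step 13
Reactants: 18 methyl (2S,3R,4R)-4-{2-[2-(2,2-dimethyl-1,3-benzodioxol-5-yl)ethoxy]-2-oxoethyl}-3-formyl-2-methyl-3,4-dihydro-2H-pyran-5-carboxylate
Product: 19 methyl (2S,3R,4R)-4-{2-[2-(3,4-dihydroxyphenyl)ethoxy]-2-oxoethyl}-3-formyl-2-methyl-3,4-dihydro-2H-pyran-5-carboxylate
Conditions: CF3CO2H/H2O (9:1), CH2Cl2, 0 °C
Reagents that add atoms: none
Why: Acid-catalysed hydrolysis of the 2,2-dimethyl-1,3-benzodioxole releases the catechol and acetone; the vinylogous carbonate resists protonation at C5 and the esters are inert to cold aqueous trifluoroacetic acid. The all-pseudo-equatorial arrangement at C2–C4 should be the preferred one if any acid-promoted equilibration occurs, but exposure is kept short.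

## Compound list

1 | methyl (S)-3-hydroxybutanoate | C[C@H](O)CC(=O)OC | starting material
2 | 4-methoxybenzyl chloromethyl ether | COc1ccc(COCCl)cc1 | starting material
3 | methyl (2S,3S)-3-hydroxy-2-{[(4-methoxyphenyl)methoxy]methyl}butanoate | C[C@H](O)[C@H](COCc1ccc(OC)cc1)C(=O)OC | intermediate
4 | methyl (2S,3S)-2-{[(4-methoxyphenyl)methoxy]methyl}-3-[(triethylsilyl)oxy]butanoate | CC[Si](CC)(CC)O[C@@H](C)[C@H](COCc1ccc(OC)cc1)C(=O)OC | intermediate
5 | (2S,3S)-2-{[(4-methoxyphenyl)methoxy]methyl}-3-[(triethylsilyl)oxy]butanal | CC[Si](CC)(CC)O[C@@H](C)[C@H](COCc1ccc(OC)cc1)C=O | intermediate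
6 | hydroxytyrosol | OCCc1ccc(O)c(O)c1 | starting material
7 | 2-(2,2-dimethyl-1,3-benzodioxol-5-yl)ethan-1-ol | OCCc1ccc2OC(C)(C)Oc2c1 | intermediate
8 | (diethoxyphosphoryl)acetic acid | CCOP(=O)(CC(=O)O)OCC | starting material
9 | 2-(2,2-dimethyl-1,3-benzodioxol-5-yl)ethyl (diethoxyphosphoryl)acetate | CCOP(=O)(CC(=O)OCCc1ccc2OC(C)(C)Oc2c1)OCC | intermediate
10 | 2-(2,2-dimethyl-1,3-benzodioxol-5-yl)ethyl (2E,4S,5S)-4-{[(4-methoxyphenyl)methoxy]methyl}-5-[(triethylsilyl)oxy]hex-2-enoate | CC[Si](CC)(CC)O[C@@H](C)[C@H](COCc1ccc(OC)cc1)/C=C/C(=O)OCCc1ccc2OC(C)(C)Oc2c1 | intermediate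
11 | 2-(2,2-dimethyl-1,3-benzodioxol-5-yl)ethyl (2E,4S,5S)-5-hydroxy-4-{[(4-methoxyphenyl)methoxy]methyl}hex-2-enoate | C[C@H](O)[C@H](COCc1ccc(OC)cc1)/C=C/C(=O)OCCc1ccc2OC(C)(C)Oc2c1 | intermediate
12 | methyl malonyl chloride (methyl 3-chloro-3-oxopropanoate) | COC(=O)CC(=O)Cl | starting material
13 | 1-[(2S,3S,4E)-6-[2-(2,2-dimethyl-1,3-benzodioxol-5-yl)ethoxy]-3-{[(4-methoxyphenyl)methoxy]methyl}-6-oxohex-4-en-2-yl] 3-methyl propanedioate | COC(=O)CC(=O)O[C@@H](C)[C@H](COCc1ccc(OC)cc1)/C=C/C(=O)OCCc1ccc2OC(C)(C)Oc2c1 | intermediate
14 | methyl (3R,4R,5S,6S)-4-{2-[2-(2,2-dimethyl-1,3-benzodioxol-5-yl)ethoxy]-2-oxoethyl}-5-{[(4-methoxyphenyl)methoxy]methyl}-6-methyl-2-oxooxane-3-carboxylate | O=C1O[C@@H](C)[C@H](COCc2ccc(OC)cc2)[C@@H](CC(=O)OCCc2ccc3OC(C)(C)Oc3c2)[C@@H]1C(=O)OC | intermediate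
15 | methyl (2S,3S,4R)-4-{2-[2-(2,2-dimethyl-1,3-benzodioxol-5-yl)ethoxy]-2-oxoethyl}-3-{[(4-methoxyphenyl)methoxy]methyl}-2-methyl-6-[(trifluoromethanesulfonyl)oxy]-3,4-dihydro-2H-pyran-5-carboxylate | COC(=O)C1=C(OS(=O)(=O)C(F)(F)F)O[C@@H](C)[C@H](COCc2ccc(OC)cc2)[C@H]1CC(=O)OCCc1ccc2OC(C)(C)Oc2c1 | intermediate
16 | methyl (2S,3S,4R)-4-{2-[2-(2,2-dimethyl-1,3-benzodioxol-5-yl)ethoxy]-2-oxoethyl}-3-{[(4-methoxyphenyl)methoxy]methyl}-2-methyl-3,4-dihydro-2H-pyran-5-carboxylate | COC(=O)C1=CO[C@@H](C)[C@H](COCc2ccc(OC)cc2)[C@H]1CC(=O)OCCc1ccc2OC(C)(C)Oc2c1 | intermediate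
17 | methyl (2S,3S,4R)-4-{2-[2-(2,2-dimethyl-1,3-benzodioxol-5-yl)ethoxy]-2-oxoethyl}-3-(hydroxymethyl)-2-methyl-3,4-dihydro-2H-pyran-5-carboxylate | COC(=O)C1=CO[C@@H](C)[C@H](CO)[C@H]1CC(=O)OCCc1ccc2OC(C)(C)Oc2c1 | intermediate (not isolated)
18 | methyl (2S,3R,4R)-4-{2-[2-(2,2-dimethyl-1,3-benzodioxol-5-yl)ethoxy]-2-oxoethyl}-3-formyl-2-methyl-3,4-dihydro-2H-pyran-5-carboxylate | COC(=O)C1=CO[C@@H](C)[C@H](C=O)[C@H]1CC(=O)OCCc1ccc2OC(C)(C)Oc2c1 | intermediate
19 | methyl (2S,3R,4R)-4-{2-[2-(3,4-dihydroxyphenyl)ethoxy]-2-oxoethyl}-3-formyl-2-methyl-3,4-dihydro-2H-pyran-5-carboxylate | COC(=O)C1=CO[C@@H](C)[C@H](C=O)[C@H]1CC(=O)OCCc1ccc(O)c(O)c1 | target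

## Step count and least certain steps

Total: 13 steps. Longest linear sequence: 11 steps (steps 1–3 and 6–13, from 1); steps 4 and 5 form the side branch from 6.

Step 10 (proposed new method). The likely failure is sulfonylation at the ester oxygen in place of the lactone oxygen, or hydrolysis of the activated ketene acetal triflate back to the lactone during handling; the same lability would also undermine step 11. The fallback uses known chemistry, sets out from 14 and rejoins at 16. Krapcho demethoxycarbonylation (LiCl, wet DMSO, 130 °C) should give the lactone 2-(2,2-dimethyl-1,3-benzodioxol-5-yl)ethyl 2-[(2S,3S,4S)-3-{[(4-methoxyphenyl)methoxy]methyl}-2-methyl-6-oxooxan-4-yl]acetate F1. Condensation at the more acidic lactone α-position with tert-butoxybis(dimethylamino)methane should give the enamino lactone F2. Acidic methanol (HCl, MeOH, 0 °C → rt) then brings about the acyl-lactone rearrangement: methanol opens the lactone to the methyl ester and O1 closes onto the new formyl carbon to give the 6-methoxy acetal F3, from which TsOH in warm toluene eliminates methanol to give 16. In this detour the introduced formyl carbon becomes C6 and the former lactone carbonyl becomes the ester carbon; C2, C3 and C4 are not touched. The arm ester must be watched for exchange in acidic methanol.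

Step 9 (key step). The likely failure is insufficient facial discrimination at C4 under kinetic control, that is, closure through the chair with the enoate axial, while retro-Michael equilibration is too slow at room temperature to correct it. The fallback reverses the polarity, sets out from 5 (with 7) and rejoins at 14. Knoevenagel condensation of 5 with dimethyl malonate (piperidinium acetate, CH2Cl2, 4 Å MS) gives dimethyl 2-[(2S,3S)-2-{[(4-methoxyphenyl)methoxy]methyl}-3-[(triethylsilyl)oxy]butylidene]propanedioate F4. The lithium enolate (LiN(iPr)2, THF, −78 °C) of 2-(2,2-dimethyl-1,3-benzodioxol-5-yl)ethyl acetate F5, made from 7 with acetic anhydride and pyridine, is added to F4. The ester cis to C3 locks C3–H in the alkene plane by allylic strain, and attack anti to the larger silyloxyethyl branch should give the Michael adduct F6 with the same C4 configuration as 14. TsOH in CH2Cl2 then removes the silyl group and lactonises the C2 hydroxyl onto a malonate ester to give 14.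

Step 1. The likely failure is O-alkylation of the lithium alkoxide by the very reactive chloromethyl ether, or loss of the electrophile by decomposition, so that conversion at carbon stays low. The fallback sets out from 1 and rejoins at 3. The same dianion is trapped with monomeric formaldehyde in an anti-selective aldol reaction to give methyl (2S,3S)-3-hydroxy-2-(hydroxymethyl)butanoate F7. The primary hydroxyl is then etherified selectively through the dibutylstannylene acetal (Bu2SnO, toluene, reflux; then 4-methoxybenzyl chloride, Bu4NI) to give 3.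

Step 13. The likely failure is slow cleavage of the robust benzodioxole, which forces long exposure to aqueous acid and with it ring opening at O1–C2 by retro-oxa-Michael reaction, epimerisation, or hydration of the enol ether. The fallback moves the unmasking of the catechol to neutral hydrogenolysis, sets out from 16 and rejoins at 19. LiOH (THF/H2O, 0 °C) saponifies the aliphatic arm ester in preference to the deactivated vinylogous carbonate and gives the acid 2-[(2S,3S,4R)-5-(methoxycarbonyl)-3-{[(4-methoxyphenyl)methoxy]methyl}-2-methyl-3,4-dihydro-2H-pyran-4-yl]acetic acid F8, with 7 set free. F8 is esterified (DCC, DMAP) with 2-[3,4-bis(benzyloxy)phenyl]ethan-1-ol F9, made from 6 with benzyl bromide and K2CO3 in acetone, to give the dibenzyl analogue of 16 F10. DDQ and then Dess–Martin periodinane, as in step 12, give the dibenzyl aldehyde F12 through the alcohol F11. Hydrogenolysis (H2, palladium on carbon, EtOAc, rt) then removes both benzyl groups to give 19; the push–pull C5=C6 bond is expected to resist these conditions.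

## Further compounds

F1 | step 10 | 2-(2,2-dimethyl-1,3-benzodioxol-5-yl)ethyl 2-[(2S,3S,4S)-3-{[(4-methoxyphenyl)methoxy]methyl}-2-methyl-6-oxooxan-4-yl]acetate | O=C1O[C@@H](C)[C@H](COCc2ccc(OC)cc2)[C@@H](CC(=O)OCCc2ccc3OC(C)(C)Oc3c2)C1
F2 | step 10 | 2-(2,2-dimethyl-1,3-benzodioxol-5-yl)ethyl 2-[(2S,3S,4R)-5-[(dimethylamino)methylidene]-3-{[(4-methoxyphenyl)methoxy]methyl}-2-methyl-6-oxooxan-4-yl]acetate | CN(C)C=C1C(=O)O[C@@H](C)[C@H](COCc2ccc(OC)cc2)[C@H]1CC(=O)OCCc1ccc2OC(C)(C)Oc2c1
F3 | step 10 | methyl (2S,3S,4R)-4-{2-[2-(2,2-dimethyl-1,3-benzodioxol-5-yl)ethoxy]-2-oxoethyl}-6-methoxy-3-{[(4-methoxyphenyl)methoxy]methyl}-2-methyloxane-5-carboxylate (mixture of epimers at C5 and C6) | COC(=O)C1C(OC)O[C@@H](C)[C@H](COCc2ccc(OC)cc2)[C@H]1CC(=O)OCCc1ccc2OC(C)(C)Oc2c1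
F4 | step 9 | dimethyl 2-[(2S,3S)-2-{[(4-methoxyphenyl)methoxy]methyl}-3-[(triethylsilyl)oxy]butylidene]propanedioate | CC[Si](CC)(CC)O[C@@H](C)[C@H](COCc1ccc(OC)cc1)C=C(C(=O)OC)C(=O)OC
F5 | step 9 | 2-(2,2-dimethyl-1,3-benzodioxol-5-yl)ethyl acetate | CC(=O)OCCc1ccc2OC(C)(C)Oc2c1
F6 | step 9 | dimethyl 2-[(1R,2S,3S)-1-{2-[2-(2,2-dimethyl-1,3-benzodioxol-5-yl)ethoxy]-2-oxoethyl}-2-{[(4-methoxyphenyl)methoxy]methyl}-3-[(triethylsilyl)oxy]butyl]propanedioate | CC[Si](CC)(CC)O[C@@H](C)[C@H](COCc1ccc(OC)cc1)[C@@H](CC(=O)OCCc1ccc2OC(C)(C)Oc2c1)C(C(=O)OC)C(=O)OC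
F7 | step 1 | methyl (2S,3S)-3-hydroxy-2-(hydroxymethyl)butanoate | C[C@H](O)[C@H](CO)C(=O)OC
F8 | step 13 | 2-[(2S,3S,4R)-5-(methoxycarbonyl)-3-{[(4-methoxyphenyl)methoxy]methyl}-2-methyl-3,4-dihydro-2H-pyran-4-yl]acetic acid | COC(=O)C1=CO[C@@H](C)[C@H](COCc2ccc(OC)cc2)[C@H]1CC(=O)O
F9 | step 13 | 2-[3,4-bis(benzyloxy)phenyl]ethan-1-ol | OCCc1ccc(OCc2ccccc2)c(OCc2ccccc2)c1
F10 | step 13 | methyl (2S,3S,4R)-4-(2-{2-[3,4-bis(benzyloxy)phenyl]ethoxy}-2-oxoethyl)-3-{[(4-methoxyphenyl)methoxy]methyl}-2-methyl-3,4-dihydro-2H-pyran-5-carboxylate | COC(=O)C1=CO[C@@H](C)[C@H](COCc2ccc(OC)cc2)[C@H]1CC(=O)OCCc1ccc(OCc2ccccc2)c(OCc2ccccc2)c1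
F11 | step 13 | methyl (2S,3S,4R)-4-(2-{2-[3,4-bis(benzyloxy)phenyl]ethoxy}-2-oxoethyl)-3-(hydroxymethyl)-2-methyl-3,4-dihydro-2H-pyran-5-carboxylate | COC(=O)C1=CO[C@@H](C)[C@H](CO)[C@H]1CC(=O)OCCc1ccc(OCc2ccccc2)c(OCc2ccccc2)c1
F12 | step 13 | methyl (2S,3R,4R)-4-(2-{2-[3,4-bis(benzyloxy)phenyl]ethoxy}-2-oxoethyl)-3-formyl-2-methyl-3,4-dihydro-2H-pyran-5-carboxylate | COC(=O)C1=CO[C@@H](C)[C@H](C=O)[C@H]1CC(=O)OCCc1ccc(OCc2ccccc2)c(OCc2ccccc2)c1
A1 | alternative 1 | methyl (2Z)-2-[(2S,3R,4R)-3-formyl-2-methyl-6-oxooxan-4-yl]-3-hydroxyprop-2-enoate | O=C1C[C@@H](/C(C(=O)OC)=C/O)[C@@H](C=O)[C@H](C)O1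
A2 | alternative 1 | (6S)-6-methyl-3,6-dihydro-2H-pyran-2-one | O=C1CC=C[C@H](C)O1
A3 | alternative 1 | methyl 2-formyl-3-hydroxyprop-2-enoate (enol of methyl diformylacetate) | COC(=O)C(C=O)=CO
A4 | alternative 2 | tert-butyl (2S,3R,4S)-4-(2-methoxy-2-oxoethyl)-2-methyl-6-oxooxane-3-carboxylate | O=C1O[C@@H](C)[C@H](C(=O)OC(C)(C)C)[C@@H](CC(=O)OC)C1
A5 | alternative 2 | dimethyl 3-[1-(tert-butoxy)-1,3-dioxobutan-2-yl]pentanedioate (racemic) | CC(=O)C(C(=O)OC(C)(C)C)C(CC(=O)OC)CC(=O)OC
A6 | alternative 3 | methyl (2S,3R,4R)-4-{2-[2-(2,2-dimethyl-1,3-benzodioxol-5-yl)ethoxy]-2-oxoethyl}-3-formyl-2-methyl-3,4-dihydro-2H-pyran-5-carboxylate (identical with 18) | COC(=O)C1=CO[C@@H](C)[C@H](C=O)[C@H]1CC(=O)OCCc1ccc2OC(C)(C)Oc2c1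
A7 | alternative 3 | 5-[2-(2,2-dimethyl-1,3-benzodioxol-5-yl)ethyl] 1-methyl (2E,3E)-2-({[(2S)-4-oxobutan-2-yl]oxy}methylidene)pent-3-enedioate | O=CC[C@H](C)O/C=C(/C(=O)OC)\C=C\C(=O)OCCc1ccc2OC(C)(C)Oc2c1
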